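The data were computed for an exercise, and the scatter is random.

At early times the birch run makes 32.8 mM of product by 2.7 min. By 16 min it stands at 61.4 mM, with 139 mM of starting material and 239 mM of partner still in the flask. So neither reactant has run out in the birch run, yet it has stalled.

| flask | starting material | partner | free catalyst | time |
|---|---|---|---|---|
| birch | 200 mM | 300 mM | 0.400 mM |  |
| ash | 120 mM | 220 mM | 0.400 mM |  |
| oak | 400 mM | 300 mM | 0.400 mM |  |
| cedar | 200 mM | 150 mM | 0.400 mM |  |
| larch | 920 mM | 300 mM | 0.400 mM | 16 min |

- birch run (time / min: [product] / mM): 2.7: 32.8; 5.3: 50.4; 8.0: 55.3; 11: 55.9; 13: 60.7; 16: 61.4
- ash run (time / min: [product] / mM): 2.7: 18.5; 5.3: 31.0; 8.0: 33.0; 11: 38.6; 13: 38.2; 16: 38.7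
- oak run (time / min: [product] / mM): 2.7: 42.1; 5.3: 75.3; 8.0: 89.7; 11: 101.6; 13: 114.4; 16: 114.8
- cedar run (time / min: [product] / mM): 2.7: 22.1; 5.3: 35.2; 8.0: 43.4; 11: 55.4; 13: 54.9; 16: 57.2

(readings scatter by 2 mM)

- reaction order in [partner] at the outset, round the charge of the birch run, defined at two percent of the starting material turned into product
- reaction order in [starting material] at the outset, round the charge of the birch run, defined at two percent of the starting material turned into product (one fixed amount of product, the same in the runs compared)
- product in the larch run at 16 min, as a share of the starting material charged
- which of these the readings show (the catalyst dies by itself / the second partner is lost by itself / the second partner pairs with itself / the product decays / the second partner kills the catalyst / nothing beyond the main steps)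

- Overall: starting material + partner -> product, with free catalyst as catalyst.
- Constant volume, constant temperature.
- The analysis sees a species whether free or bound.
- "The second partner" is partner.
- An order is taken over about fifteen percent of the charge, up and down.

We carry one quantity, the reach: the share of the starting material charged that has become product when a run stalls. The zero of our scale is a share that does not move with the charge, and the last readings lie close to it:

birch 30.7%, ash 32.3%, oak 28.7%, cedar 28.6%

reach = mean of these = 30.1%

The cedar run has half the partner of the birch run. It starts slower, 22.1 mM against 32.8 mM at 2.7 min, but its last reading is 28.6% of the starting material charged, against 30.7% in the birch run. We take it that the partner kills the catalyst.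

Now we bracket the larch run. Its partner, the limiting reagent (300 mM against 920 mM), allows 32.6%, but we take the lower reach as the ceiling. For a floor we take the oak run's amount at 16 min, since the larch run has the same 300 mM of partner and more starting material:

floor = 12.5%

To tighten this we read orders from the first readings, and scale the oak run's early pace to the larch charge:

order in starting material, oak over birch = 0.360

order in partner, birch over cedar = 0.570

early pace, larch = 21.0 mM min⁻¹

clock = reach amount / pace = 13.1 min

share at 16 min = reach × (1 − exp(−time/clock)) = 21.2%

This counts no drain of partner, though 105 mM of it would then remain.

The forecast gives an order of 1 in partner, which differs from our reading, an order of 0.36 in starting material, 20% for the larch run, above our floor and below the reach, and the verdict that the second partner kills the catalyst, saying in its own words: “Product per catalyst lost is then independent of partner.”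

The larch run gives 20.5% at 16 min, below our 21.2%, with orders 0.51 in partner and 0.39 in starting material, and the choice is the second partner kills the catalyst.

    free catalyst + starting material ⇌ catalyst-substrate complex, settled at all times (2.850 L mol⁻¹)
    catalyst-substrate complex + partner ⇌ ternary complex, settled at all times (9.180 L mol⁻¹)
    ternary complex → product + free catalyst (82.20 min⁻¹)
    free catalyst + partner → spent catalyst + partner (2.190 L mol⁻¹ min⁻¹)

At 16 min the larch run stands at 68.1% of the reach. In the oak run a quarter of the starting material, 83.1% of the reach, has turned by 10.3 min, and in the ash run by 5.46 min.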